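# Proposed synthesis of (2S,3S)-17 by benzannulation of a diarylbutyrolactone

## The problem

Compound 17 is a 2,3-trans-2,3-diaryl-2,3-dihydro-1-benzofuran. C2 (S) carries a catechol ring, C3 (S) a 3,5-dihydroxyphenyl ring, and the fused ring A carries a free hydroxyl at C6 and an (E)-3,5-dihydroxystyryl group at C5. Ring A is therefore a resorcinol (oxygen at C6 and C7a) with carbon substituents at C3a and C5. Electrophilic substitution of a resorcinol does not give this pattern cleanly, because C7 between the two oxygens competes with C5.

Only C3 has to be set absolutely. The C2–O1 bond is benzylic and para to a catechol oxygen, so it ionises readily and recloses trans under the control of C3; C3 can control C2, but not the reverse. Once ring A is aromatic, C3 is a diarylmethine that is neither enolisable nor ionisable.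

Seven phenols, an electron-rich stilbene and the labile C2–O1 bond rule out oxidants, hot strong acid and hydrogenation late in the route. The phenols must stay masked to the end and the alkene should arrive late.

The feature that allows a short approach lies in ring A (C3a, C4, C5, C6, C7, C7a). C7a with its oxygen and C3a with its bond to C3 are the carbonyl carbon and α-carbon of a γ-butyrolactone whose β- and γ-carbons are C3 and C2. C4 to C7, with the carbon substituent on C5 and the oxygen on C6, are the four-carbon chain of an alkoxymethylene acetoacetate. Ring A can thus be grown onto a lactone that already holds both aryl groups and the C3 stereocentre.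

## Retrosynthesis

**17 ⇒ 16.** The seven O–H bonds are traced back to O–CH3 bonds. Methyl ethers are chosen because 1, 2 and 15 carry them as purchased and because they are inert to every enolate, hydride, acid and base on the way. Benzyl ethers could be hydrogenolysed only together with the stilbene, and silyl ethers would not survive the alkoxide stage of the ring synthesis. 16 is non-polar and not oxidisable, so it is far easier to handle than 17. The forward reaction must cleave seven aryl methyl ethers without losing the C2 configuration or adding acid across the alkene.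

**16 ⇒ 14 + 15.** The stilbene C=C bond is cut. A Horner–Wadsworth–Emmons reaction of a benzylphosphonate gives the E alkene reliably. The neighbouring aryl–vinyl cut (Heck) would need a halide at C5, whereas the ring synthesis below leaves an ester there, which is a latent aldehyde. 14 is smaller than 16 by the whole styryl unit. The base must deprotonate 15 and not C3–H of 14.

**14 ⇒ 13 ⇒ 12 ⇒ 11.** No skeletal bond is cut. The aldehyde goes back through benzylic alcohol 13 to ethyl ester 12, and the C6 methyl ether goes back to the free phenol of 11. Capping C6–OH costs one step, but it lets reduction, oxidation and olefination run without an acidic phenol beside the reacting carbon. The methyl group leaves with the other six at the end.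

**11 ⇒ 10.** O1–C2 is cut, giving a 2-hydroxyaryl diarylethanol. Closure through the 3,4-dimethoxybenzylic cation is preferred over an invertive displacement because it is stereoconvergent: whatever the carbinol configuration, C3 steers the phenol to the trans face. After this cut C2 is no longer a stereochemical problem and only C3 remains.

**10 ⇒ 7 + 8.** C3a–C4 and C7–C7a are cut, which dissolves ring A into the α-carbon and carbonyl of lactone 7 and the four-carbon unit 8. Cutting C3–C3a instead would keep ring A as a purchased arene, but it would need an enantioselective diarylmethine synthesis and a regioselective resorcinol substitution. Cutting C2–C3 would need a carbene insertion. Here 7 is simpler than 10 by an entire, fully substituted benzene ring, and the C5 ester, C6–OH and C7a–OH appear in place without any aromatic substitution. The forward reaction must join the lactone enolate to the ethoxymethylene carbon and then let the methyl ketone acylate on carbon, not on oxygen.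

**7 ⇒ 5.** The lactone C–O bond and the carbinol C–H bond are cut, leading to racemic γ-keto ester 5. The stereocentre of 5 lies between an aroyl and an aryl group and racemises easily, so a dynamic kinetic transfer hydrogenation can set both centres from the racemate. Setting this centre first by auxiliary-controlled alkylation and adding the aryl ketone afterwards would risk exactly this racemisation. The reduction must be fast for only one enantiomer of 5. 7 must be diastereomerically pure, because after the cationic closure a diastereomeric impurity at the diarylmethine carbon becomes an enantiomeric one.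

**5 ⇒ 3 + 4, and 3 ⇒ 1 + 2.** The CH–CH2 bond of 5 is cut to the enolate of deoxybenzoin 3 and bromoacetate 4. The aryl–CH2 bond of 3 is cut to acetophenone 1 and aryl bromide 2 (palladium-catalysed α-arylation). The other cut of 3, at the acyl–aryl bond (Friedel–Crafts acylation), would set two electron-rich arenes in competition for the acylium ion. Compounds 1, 2, 4, 8 and 15 are commercial.

## Roads not taken

**Alternative 1:** The cut is at the C2–aryl and C3–aryl bonds of an intact benzofuran. In the forward sense the aryllithium A3 adds to the benzofuran-2-yl boronic ester A2. An arylpalladium species from the triflate A4 then attacks C3 of the boronate complex while the catechol ring migrates from boron to C2 on the opposite face, giving A1 with the aryl groups anti.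
- Merits: it is the most convergent plan. Both aryl groups and both stereocentres arrive in one operation, the anti relationship is built into the mechanism, and ring A with its masked C5 aldehyde is handled as a flat aromatic. A stereoretentive protodeboronation and acetal hydrolysis would reach 14 directly.
- Weak points: conjunctive coupling with dearomatisation is not established for benzofuranyl boronates. Direct Suzuki-type transfer from the boronate competes. Absolute control rests on a chiral palladium ligand untested on this heteroarene. A1 is a tertiary, benzylic, α-oxygenated boronic ester whose protodeboronation with retention is itself uncertain. A2 needs its own multistep preparation.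
- Comparison: this road could be shorter after the key step. Against that, the chosen plan confines its one unproven reaction to a step that creates no stereocentre, and takes the absolute configuration from a reduction of a well-established type.

**Alternative 2:** The cut is at C2–C3. The diaryldiazomethane A6 gives a rhodium carbene at C3 that inserts into the benzylic ether C–H bond and closes the dihydrofuran ring; acid then equilibrates C2 to give the trans bromide A5.
- Merits: enantioselective insertion of donor/donor carbenes into benzylic ether C–H bonds with chiral dirhodium tetracarboxylates is an established route to 2,3-diaryl dihydrobenzofurans. Ring A is bought, and the bromide of A5 would allow a single Heck coupling with the appropriate styrene to reach 16. In precedent for its key step and in the length of its endgame this road is better than the chosen one.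
- Weak points: A6 needs four to five steps (etherification, aryl addition, oxidation, hydrazone, oxidation). The native cis selectivity must be corrected by acid. The very electron-rich 3,4-dimethoxybenzyl ether invites oxidation and ylide pathways. A diazo intermediate and a costly chiral dirhodium catalyst are required.
- Comparison: the chosen plan sets against this the assembly of ring A with all its substituents from two cheap esters, no diazo chemistry, absolute control from a ruthenium catalyst at low loading, and a new benzannulation of wider use. This road is retained as the fallback for the key step.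

**Alternative 3:** The cut dissolves the two 3,5-dihydroxyphenyl rings, each at the C2–C7 bond of a triketo ester chain. Heating the bis(diketo-dioxinone) A8 in an alcohol unmasks two 3,5,7-triketo esters, and a carbonate base closes both by aldol condensation and aromatisation to A7.
- Merits: it is biomimetic, forms two rings at once, and four of the seven phenols are born free, so the final deprotection is milder than in the chosen plan.
- Weak points: it builds the two rings that can be bought as 3,5-dimethoxyphenyl units and leaves the hard parts, ring A and the stereocentres, to an unspecified earlier phase. In A8, C3 is α to a ketone and β to the ring oxygen, so the base of the key step can epimerise it and expel the C7a phenoxide by E1cB. The two ester groups of A7 must afterwards be removed by hydrolysis and decarboxylation, and three methyl ethers still need cleavage.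
- Comparison: the chosen plan must cleave seven methyl ethers, which is harsher, but it is much shorter and never places the C3 stereocentre next to a carbonyl after it has been set.

Key step: step 4

Assumption: the dynamic kinetic reduction in step 3 is taken to follow Felkin–Anh control and to give the cis lactone; only the diarylmethine configuration matters downstream, because the carbinol centre is erased in step 5.

## Route

Step 1
Reactants: 1 3',4'-dimethoxyacetophenone; 2 1-bromo-3,5-dimethoxybenzene
Product: 3 1-(3,4-dimethoxyphenyl)-2-(3,5-dimethoxyphenyl)ethan-1-one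
Conditions: Pd(OAc)2 (2 mol %), Xantphos (2.5 mol %), NaOt-Bu (2.2 equiv), toluene, 80 °C
Reagents that add atoms: none
Why: Palladium-catalysed ketone α-arylation (Buchwald–Hartwig type): oxidative addition of 2 to zerovalent palladium, enolate transmetalation and reductive elimination. Aryl methyl ketones stop at monoarylation because the product enolate is more hindered and less nucleophilic.

Step 2
Reactants: 3 1-(3,4-dimethoxyphenyl)-2-(3,5-dimethoxyphenyl)ethan-1-one; 4 ethyl bromoacetate
Product: 5 ethyl 4-(3,4-dimethoxyphenyl)-3-(3,5-dimethoxyphenyl)-4-oxobutanoate (racemic)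
Conditions: NaH (1.05 equiv), THF, 0 °C; then 4, 0 °C → rt
Reagents that add atoms: none
Why: C-alkylation of a deoxybenzoin enolate with an α-halo ester, a standard enolate alkylation (SN2). The product is less acidic and more hindered than 3, which limits dialkylation.

Step 3
Reactants: 5 ethyl 4-(3,4-dimethoxyphenyl)-3-(3,5-dimethoxyphenyl)-4-oxobutanoate (racemic)
Product: 7 (4R,5R)-5-(3,4-dimethoxyphenyl)-4-(3,5-dimethoxyphenyl)dihydrofuran-2(3H)-one (aryl groups cis), via ethyl (3R,4R)-hydroxy ester 6 (not isolated)
Conditions: RuCl(p-cymene)[(R,R)-TsDPEN] (1 mol %), HCO2H/Et3N (1:1), DMF, 40 °C; then PPTS (10 mol %), toluene, 60 °C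
Reagents that add atoms: none
Why: Noyori asymmetric transfer hydrogenation with dynamic kinetic resolution, followed by lactonisation. The (R,R)-catalyst should deliver hydride to aryl ketones to give the (R)-carbinol, and the matched (3R)-enantiomer of 5 reacts with hydride anti to the 3,5-dimethoxyphenyl group (Felkin–Anh) while the other enantiomer racemises through the enol. The lactone is purified to a single diastereomer by crystallisation or chromatography so that the diarylmethine carbon is homogeneous.

Step 4
Reactants: 7 (4R,5R)-5-(3,4-dimethoxyphenyl)-4-(3,5-dimethoxyphenyl)dihydrofuran-2(3H)-one; 8 ethyl 2-(ethoxymethylene)-3-oxobutanoate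
Product: 10 ethyl 5-[(1S,2R)-2-(3,4-dimethoxyphenyl)-1-(3,5-dimethoxyphenyl)-2-hydroxyethyl]-2,4-dihydroxybenzoate, via alkylidene acetoacetate adduct 9 (not isolated)
Conditions: LiN(SiMe3)2 (1.05 equiv), THF, −78 °C; 8 (1.0 equiv), −78 → 0 °C; then NaOEt (3 equiv), EtOH, 60 °C; cold 1 M HCl to pH 4
Reagents that add atoms: none
Why: Proposed new method: the lithium enolate of 7 should add to the ethoxymethylene carbon of 8 and the adduct lose ethoxide (addition–elimination, C3a–C4) to give 9, which the liberated ethoxide turns into a delocalised anion whose double bonds isomerise freely; under equilibrating NaOEt/EtOH the minor methyl ketone enolate tautomer attacks the lactone carbonyl (or the ethyl ester formed from it by ethanolysis) to make C7–C7a, the tetrahedral intermediate expels the C2 alkoxide, and the cyclohexenedione tautomerises irreversibly to the resorcinol bis-phenoxide. The closest known reaction type is the Michael–Claisen synthesis of resorcylates from malonate-type enolates with alkoxymethylene or alkynyl ketones, and of cyclohexane-1,3-diones as in the dimedone synthesis; new here is a singly activated lactone enolate as donor whose own ring carbonyl is the acyl acceptor. Ring A closes in the 6-exo-trig mode at the acyl carbon (enolexo). No stereocentre is created: C3a becomes aromatic, the carbinol carbon keeps its C–O bond, and the diarylmethine carbon is β to the carbonyl and never enolisable. The step needs conjugate addition to outrun proton transfer from 8, which a pre-formed enolate at −78 °C and a base that leaves no nucleophilic amine behind should secure. It also needs acylation on carbon to win over acylation on oxygen to a 2-pyranone; the reversible alkoxide stage should secure this, since any pyranone reopens and only the aromatic phenoxide is a sink. Regiochemistry is fixed because 7 has one enolisable carbon and one acyl carbon and 8 has one electrophilic and one nucleophilic terminus.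

Step 5
Reactants: 10 ethyl 5-[(1S,2R)-2-(3,4-dimethoxyphenyl)-1-(3,5-dimethoxyphenyl)-2-hydroxyethyl]-2,4-dihydroxybenzoate
Product: 11 ethyl (2S,3S)-2-(3,4-dimethoxyphenyl)-3-(3,5-dimethoxyphenyl)-6-hydroxy-2,3-dihydro-1-benzofuran-5-carboxylate
Conditions: CF3CO2H (5 equiv), CH2Cl2 (dilute), 0 °C → rt
Reagents that add atoms: none
Why: Acid-mediated cyclodehydration: the 3,4-dimethoxybenzylic alcohol ionises and the adjacent phenol (4-OH of the benzoate) captures the cation in a 5-exo closure. C2 is set trans to the C3 aryl group under C3 control, and reversible ionisation leads to the more stable trans isomer whatever the carbinol configuration.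

Step 6
Reactants: 11 ethyl (2S,3S)-2-(3,4-dimethoxyphenyl)-3-(3,5-dimethoxyphenyl)-6-hydroxy-2,3-dihydro-1-benzofuran-5-carboxylate
Product: 12 ethyl (2S,3S)-2-(3,4-dimethoxyphenyl)-3-(3,5-dimethoxyphenyl)-6-methoxy-2,3-dihydro-1-benzofuran-5-carboxylate
Conditions: MeI, K2CO3, DMF, 40 °C
Reagents that add atoms: iodomethane, CI
Why: Williamson O-methylation of the only remaining phenol. Neither stereocentre is acidic towards carbonate, and no free para-hydroxyl is present that could open the ring.

Step 7
Reactants: 12 ethyl (2S,3S)-2-(3,4-dimethoxyphenyl)-3-(3,5-dimethoxyphenyl)-6-methoxy-2,3-dihydro-1-benzofuran-5-carboxylate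
Product: 13 [(2S,3S)-2-(3,4-dimethoxyphenyl)-3-(3,5-dimethoxyphenyl)-6-methoxy-2,3-dihydro-1-benzofuran-5-yl]methanol
Conditions: LiAlH4, THF, 0 °C
Reagents that add atoms: none
Why: Hydride reduction of an aryl ester to the benzylic alcohol. Ethers and the dihydrobenzofuran are inert.

Step 8
Reactants: 13 [(2S,3S)-2-(3,4-dimethoxyphenyl)-3-(3,5-dimethoxyphenyl)-6-methoxy-2,3-dihydro-1-benzofuran-5-yl]methanol
Product: 14 (2S,3S)-2-(3,4-dimethoxyphenyl)-3-(3,5-dimethoxyphenyl)-6-methoxy-2,3-dihydro-1-benzofuran-5-carbaldehyde
Conditions: MnO2 (activated, excess), CH2Cl2, rt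
Reagents that add atoms: none
Why: Selective oxidation of an electron-rich benzylic alcohol by manganese dioxide. It stops at the aldehyde and should leave the dihydrofuran ring at rt untouched.

Step 9
Reactants: 14 (2S,3S)-2-(3,4-dimethoxyphenyl)-3-(3,5-dimethoxyphenyl)-6-methoxy-2,3-dihydro-1-benzofuran-5-carbaldehyde; 15 diethyl [(3,5-dimethoxyphenyl)methyl]phosphonate
Product: 16 (2S,3S)-2-(3,4-dimethoxyphenyl)-3-(3,5-dimethoxyphenyl)-5-[(E)-2-(3,5-dimethoxyphenyl)ethenyl]-6-methoxy-2,3-dihydro-1-benzofuran
Conditions: 15 (1.3 equiv), KOt-Bu (1.2 equiv), THF, 0 °C; then 14, 0 °C → rt; aq. NH4Cl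
Reagents that add atoms: none
Why: Horner–Wadsworth–Emmons olefination; benzylphosphonate anions give (E)-stilbenes through the anti oxaphosphetane. The anion is pre-formed with less base than phosphonate, so no free alkoxide is left to deprotonate C3–H and open the ring by E1cB.

Step 10
Reactants: 16 (2S,3S)-2-(3,4-dimethoxyphenyl)-3-(3,5-dimethoxyphenyl)-5-[(E)-2-(3,5-dimethoxyphenyl)ethenyl]-6-methoxy-2,3-dihydro-1-benzofuran
Product: 17 4-[(2S,3S)-3-(3,5-dihydroxyphenyl)-5-[(E)-2-(3,5-dihydroxyphenyl)ethenyl]-6-hydroxy-2,3-dihydro-1-benzofuran-2-yl]benzene-1,2-diol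
Conditions: BBr3 (12 equiv), CH2Cl2, −78 → 0 °C; then ice-water
Reagents that add atoms: none
Why: Lewis-acid cleavage of aryl methyl ethers (O-complexation, bromide attack at methyl), a standard last step for polymethoxylated stilbenes and diaryl dihydrobenzofurans. If the C2–O1 bond ionises, reclosure again gives the trans isomer, so the configuration should be retained.

## Compound list

1 | 3',4'-dimethoxyacetophenone | CC(=O)c1ccc(OC)c(OC)c1 | starting material
2 | 1-bromo-3,5-dimethoxybenzene | COc1cc(Br)cc(OC)c1 | starting material
3 | 1-(3,4-dimethoxyphenyl)-2-(3,5-dimethoxyphenyl)ethan-1-one | COc1ccc(C(=O)Cc2cc(OC)cc(OC)c2)cc1OC | intermediate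
4 | ethyl bromoacetate | CCOC(=O)CBr | starting material
5 | ethyl 4-(3,4-dimethoxyphenyl)-3-(3,5-dimethoxyphenyl)-4-oxobutanoate (racemic) | CCOC(=O)CC(c1cc(OC)cc(OC)c1)C(=O)c1ccc(OC)c(OC)c1 | intermediate
6 | ethyl (3R,4R)-4-(3,4-dimethoxyphenyl)-3-(3,5-dimethoxyphenyl)-4-hydroxybutanoate (formed in the flask) | CCOC(=O)C[C@H](c1cc(OC)cc(OC)c1)[C@@H](O)c1ccc(OC)c(OC)c1 | intermediate
7 | (4R,5R)-5-(3,4-dimethoxyphenyl)-4-(3,5-dimethoxyphenyl)dihydrofuran-2(3H)-one (aryl groups cis) | O=C1O[C@@H](c2ccc(OC)c(OC)c2)[C@@H](c2cc(OC)cc(OC)c2)C1 | intermediate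
8 | ethyl 2-(ethoxymethylene)-3-oxobutanoate (mixture of alkene isomers) | CCOC=C(C(C)=O)C(=O)OCC | starting material
9 | ethyl 2-acetyl-3-[(4R,5R)-5-(3,4-dimethoxyphenyl)-4-(3,5-dimethoxyphenyl)-2-oxooxolan-3-yl]prop-2-enoate (C3 epimers and alkene isomers, present as its enolate; formed in the flask) | O=C1O[C@@H](c2ccc(OC)c(OC)c2)[C@@H](c2cc(OC)cc(OC)c2)C1C=C(C(C)=O)C(=O)OCC | intermediate
10 | ethyl 5-[(1S,2R)-2-(3,4-dimethoxyphenyl)-1-(3,5-dimethoxyphenyl)-2-hydroxyethyl]-2,4-dihydroxybenzoate | CCOC(=O)c1cc([C@H](c2cc(OC)cc(OC)c2)[C@@H](O)c2ccc(OC)c(OC)c2)c(O)cc1O | intermediate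
11 | ethyl (2S,3S)-2-(3,4-dimethoxyphenyl)-3-(3,5-dimethoxyphenyl)-6-hydroxy-2,3-dihydro-1-benzofuran-5-carboxylate | CCOC(=O)c1cc2c(cc1O)O[C@H](c1ccc(OC)c(OC)c1)[C@H]2c1cc(OC)cc(OC)c1 | intermediate
12 | ethyl (2S,3S)-2-(3,4-dimethoxyphenyl)-3-(3,5-dimethoxyphenyl)-6-methoxy-2,3-dihydro-1-benzofuran-5-carboxylate | CCOC(=O)c1cc2c(cc1OC)O[C@H](c1ccc(OC)c(OC)c1)[C@H]2c1cc(OC)cc(OC)c1 | intermediate
13 | [(2S,3S)-2-(3,4-dimethoxyphenyl)-3-(3,5-dimethoxyphenyl)-6-methoxy-2,3-dihydro-1-benzofuran-5-yl]methanol | OCc1cc2c(cc1OC)O[C@H](c1ccc(OC)c(OC)c1)[C@H]2c1cc(OC)cc(OC)c1 | intermediate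
14 | (2S,3S)-2-(3,4-dimethoxyphenyl)-3-(3,5-dimethoxyphenyl)-6-methoxy-2,3-dihydro-1-benzofuran-5-carbaldehyde | O=Cc1cc2c(cc1OC)O[C@H](c1ccc(OC)c(OC)c1)[C@H]2c1cc(OC)cc(OC)c1 | intermediate
15 | diethyl [(3,5-dimethoxyphenyl)methyl]phosphonate | CCOP(=O)(Cc1cc(OC)cc(OC)c1)OCC | starting material
16 | (2S,3S)-2-(3,4-dimethoxyphenyl)-3-(3,5-dimethoxyphenyl)-5-[(E)-2-(3,5-dimethoxyphenyl)ethenyl]-6-methoxy-2,3-dihydro-1-benzofuran | COc1cc(OC)cc(/C=C/c2cc3c(cc2OC)O[C@H](c2ccc(OC)c(OC)c2)[C@H]3c2cc(OC)cc(OC)c2)c1 | intermediate
17 | 4-[(2S,3S)-3-(3,5-dihydroxyphenyl)-5-[(E)-2-(3,5-dihydroxyphenyl)ethenyl]-6-hydroxy-2,3-dihydro-1-benzofuran-2-yl]benzene-1,2-diol | Oc1cc(O)cc(/C=C/c2cc3c(cc2O)O[C@H](c2ccc(O)c(O)c2)[C@H]3c2cc(O)cc(O)c2)c1 | target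

## Step count and least certain steps

Total step count: 10. Longest linear sequence: 10 steps (1 or 2 to 17).

**Step 4 (key step).**
- What may go wrong: proton transfer from the acidic acetyl group of 8 may quench the lactone enolate before the C3a–C4 bond forms. Alternatively the adduct may close on oxygen to a 2-pyranone or rest as the stabilised anion, because the methyl ketone enolate needed for the Claisen closure is only a minor tautomer.
- Fallback, using known chemistry: ring A is bought as an arene and the dihydrofuran ring is closed instead. The fallback sets out from 2 and returns at 14.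
  - Commercial 5-bromo-2-hydroxy-4-methoxybenzaldehyde is O-alkylated with 3,4-dimethoxybenzyl chloride (K2CO3, DMF) to 5-bromo-2-[(3,4-dimethoxyphenyl)methoxy]-4-methoxybenzaldehyde F1.
  - The Grignard reagent from 2 adds to F1 to give the diarylmethanol F2, which MnO2 oxidises to the benzophenone F3.
  - Hydrazine converts F3 into the hydrazone F4, and MnO2 oxidises this to the diaryldiazomethane F5.
  - With the antipode of Rh2(PTAD)4 that sets (3S), the donor/donor carbene inserts into the benzylic ether C–H bond to give the cis-dihydrobenzofuran F6.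
  - CF3CO2H equilibrates C2 to the trans bromide F7, which is identical with A5.
  - Bromine–lithium exchange (n-BuLi, THF, −78 °C) and formylation with DMF give 14.

**Step 3.**
- What may go wrong: racemisation of the slow-reacting enantiomer of 5 may not keep pace with reduction, or hydride delivery may not follow the Felkin–Anh sense assumed. Either would lower the diastereomeric purity of the lactone and, after step 5, the enantiomeric purity at C3. The configuration of the diarylmethine carbon of 7 has to be confirmed before going on.
- Fallback: resolution replaces asymmetric catalysis. From 5, substrate-controlled reduction with LiBH(s-Bu)3 and lactonisation on acidic work-up give the racemic cis-lactone F8. Preparative chromatography on a chiral stationary phase returns 7, and the (4S,5S)-antipode F9 is set aside.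

**Step 5.**
- What may go wrong: before the phenol captures the benzylic cation, it may lose the C3 proton to form a triarylethylene or undergo a 1,2-hydride shift to the doubly benzylic position. Either would destroy the only persistent stereocentre.
- Fallback: an intramolecular Mitsunobu etherification of 10 (PPh3, DIAD, THF, 0 °C) closes the ring by SN2 displacement without a free cation. The (R)-carbinol of 10 is inverted, which is exactly what the trans ring of 11 requires. The fallback sets out from 10 and returns at 11 and makes no new isolated compound.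

**Step 10.**
- What may go wrong: during the long exposure needed for seven ethers, the Lewis acid may ionise the C2–O1 bond with capture by bromide, and HBr may add to or oligomerise the electron-rich stilbene.
- Fallback: the harsh step is moved ahead of the alkene and the end is made fluoride-labile. The fallback sets out from 14 and returns at 17.
  - BBr3 converts 14 into the pentahydroxy aldehyde F10.
  - TBSCl and imidazole give the pentakis(silyl ether) F11.
  - Olefination with diethyl {[3,5-bis(tert-butyldimethylsilyloxy)phenyl]methyl}phosphonate F12 (prepared separately from 3,5-dihydroxybenzyl alcohol) and LiN(SiMe3)2 at −78 → 0 °C gives the heptakis(silyl ether) F13.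
  - n-Bu4NF buffered with acetic acid releases 17.

## Further compounds

F1 | step 4 | 5-bromo-2-[(3,4-dimethoxyphenyl)methoxy]-4-methoxybenzaldehyde | O=Cc1cc(Br)c(OC)cc1OCc1ccc(OC)c(OC)c1
F2 | step 4 | {5-bromo-2-[(3,4-dimethoxyphenyl)methoxy]-4-methoxyphenyl}(3,5-dimethoxyphenyl)methanol (racemic) | OC(c1cc(OC)cc(OC)c1)c1cc(Br)c(OC)cc1OCc1ccc(OC)c(OC)c1
F3 | step 4 | {5-bromo-2-[(3,4-dimethoxyphenyl)methoxy]-4-methoxyphenyl}(3,5-dimethoxyphenyl)methanone | O=C(c1cc(OC)cc(OC)c1)c1cc(Br)c(OC)cc1OCc1ccc(OC)c(OC)c1
F4 | step 4 | hydrazone of F3 (mixture of C=N isomers) | NN=C(c1cc(OC)cc(OC)c1)c1cc(Br)c(OC)cc1OCc1ccc(OC)c(OC)c1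
F5 | step 4 | {5-bromo-2-[(3,4-dimethoxyphenyl)methoxy]-4-methoxyphenyl}(3,5-dimethoxyphenyl)diazomethane | [N-]=[N+]=C(c1cc(OC)cc(OC)c1)c1cc(Br)c(OC)cc1OCc1ccc(OC)c(OC)c1
F6 | step 4 | (2R,3S)-5-bromo-2-(3,4-dimethoxyphenyl)-3-(3,5-dimethoxyphenyl)-6-methoxy-2,3-dihydro-1-benzofuran (aryl groups cis) | Brc1cc2c(cc1OC)O[C@@H](c1ccc(OC)c(OC)c1)[C@H]2c1cc(OC)cc(OC)c1
F7 | step 4 | (2S,3S)-5-bromo-2-(3,4-dimethoxyphenyl)-3-(3,5-dimethoxyphenyl)-6-methoxy-2,3-dihydro-1-benzofuran (aryl groups trans) | Brc1cc2c(cc1OC)O[C@H](c1ccc(OC)c(OC)c1)[C@H]2c1cc(OC)cc(OC)c1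
F8 | step 3 | cis-5-(3,4-dimethoxyphenyl)-4-(3,5-dimethoxyphenyl)dihydrofuran-2(3H)-one (racemic; one enantiomer drawn) | O=C1O[C@@H](c2ccc(OC)c(OC)c2)[C@@H](c2cc(OC)cc(OC)c2)C1
F9 | step 3 | (4S,5S)-5-(3,4-dimethoxyphenyl)-4-(3,5-dimethoxyphenyl)dihydrofuran-2(3H)-one | O=C1O[C@H](c2ccc(OC)c(OC)c2)[C@H](c2cc(OC)cc(OC)c2)C1
F0 | step 5 | none | none
F10 | step 10 | (2S,3S)-2-(3,4-dihydroxyphenyl)-3-(3,5-dihydroxyphenyl)-6-hydroxy-2,3-dihydro-1-benzofuran-5-carbaldehyde | O=Cc1cc2c(cc1O)O[C@H](c1ccc(O)c(O)c1)[C@H]2c1cc(O)cc(O)c1
F11 | step 10 | pentakis(tert-butyldimethylsilyl) ether of F10 | O=Cc1cc2c(cc1O[Si](C)(C)C(C)(C)C)O[C@H](c1ccc(O[Si](C)(C)C(C)(C)C)c(O[Si](C)(C)C(C)(C)C)c1)[C@H]2c1cc(O[Si](C)(C)C(C)(C)C)cc(O[Si](C)(C)C(C)(C)C)c1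
F12 | step 10 | diethyl {[3,5-bis(tert-butyldimethylsilyloxy)phenyl]methyl}phosphonate | CCOP(=O)(Cc1cc(O[Si](C)(C)C(C)(C)C)cc(O[Si](C)(C)C(C)(C)C)c1)OCC
F13 | step 10 | heptakis(tert-butyldimethylsilyl) ether of 17 | CC(C)(C)[Si](C)(C)Oc1cc(O[Si](C)(C)C(C)(C)C)cc(/C=C/c2cc3c(cc2O[Si](C)(C)C(C)(C)C)O[C@H](c2ccc(O[Si](C)(C)C(C)(C)C)c(O[Si](C)(C)C(C)(C)C)c2)[C@H]3c2cc(O[Si](C)(C)C(C)(C)C)cc(O[Si](C)(C)C(C)(C)C)c2)c1
A1 | alternative 1 | 2-[2-(3,4-dimethoxyphenyl)-3-(3,5-dimethoxyphenyl)-5-(1,3-dioxolan-2-yl)-6-methoxy-2,3-dihydro-1-benzofuran-2-yl]-4,4,5,5-tetramethyl-1,3,2-dioxaborolane (aryl groups trans, configuration as in the SMILES) | O1CCOC1c1cc2c(cc1OC)O[C@](B1OC(C)(C)C(C)(C)O1)(c1ccc(OC)c(OC)c1)[C@H]2c1cc(OC)cc(OC)c1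
A2 | alternative 1 | 2-[5-(1,3-dioxolan-2-yl)-6-methoxy-1-benzofuran-2-yl]-4,4,5,5-tetramethyl-1,3,2-dioxaborolane | COc1cc2oc(B3OC(C)(C)C(C)(C)O3)cc2cc1C1OCCO1
A3 | alternative 1 | (3,4-dimethoxyphenyl)lithium | [Li]c1ccc(OC)c(OC)c1
A4 | alternative 1 | 3,5-dimethoxyphenyl trifluoromethanesulfonate | COc1cc(OC)cc(OS(=O)(=O)C(F)(F)F)c1
A5 | alternative 2 | (2S,3S)-5-bromo-2-(3,4-dimethoxyphenyl)-3-(3,5-dimethoxyphenyl)-6-methoxy-2,3-dihydro-1-benzofuran | Brc1cc2c(cc1OC)O[C@H](c1ccc(OC)c(OC)c1)[C@H]2c1cc(OC)cc(OC)c1
A6 | alternative 2 | {5-bromo-2-[(3,4-dimethoxyphenyl)methoxy]-4-methoxyphenyl}(3,5-dimethoxyphenyl)diazomethane | [N-]=[N+]=C(c1cc(OC)cc(OC)c1)c1cc(Br)c(OC)cc1OCc1ccc(OC)c(OC)c1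
A7 | alternative 3 | methyl 2-[(E)-2-[(2S,3S)-3-(3,5-dihydroxy-2-methoxycarbonylphenyl)-2-(3,4-dimethoxyphenyl)-6-methoxy-2,3-dihydro-1-benzofuran-5-yl]ethenyl]-4,6-dihydroxybenzoate | COC(=O)c1c(O)cc(O)cc1/C=C/c1cc2c(cc1OC)O[C@H](c1ccc(OC)c(OC)c1)[C@H]2c1cc(O)cc(O)c1C(=O)OC
A8 | alternative 3 | bis(diketo-dioxinone) precursor of A7: the C3 and C5 arms of the 2-(3,4-dimethoxyphenyl)-6-methoxy-2,3-dihydro-1-benzofuran core each end in a 2,4-dioxo chain bearing a 2,2-dimethyl-4-oxo-1,3-dioxin-6-yl group (configuration as in the SMILES) | CC1(C)OC(CC(=O)CC(=O)/C=C/c2cc3c(cc2OC)O[C@H](c2ccc(OC)c(OC)c2)[C@H]3C(=O)CC(=O)CC2=CC(=O)OC(C)(C)O2)=CC(=O)O1
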